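**Retrosynthetic overview**

- The only ring is a benzene ring. Its substituents sit on three neighbouring atoms: C1 (CO2C22H45), C2 (OH) and C3 (OH). C4, C5 and C6 carry only hydrogen, so the C4–C5 bond, opposite the crowded C1–C2–C3 edge, can be made from two terminal alkenes.
- Catechol ⇒ its non-aromatic tautomer, the cyclohex-4-ene-2,3-dione ⇒ the C3 carbinol (one oxidation) ⇒ its TBS ether.
- The six-membered carbocycle is formed once, as a cyclohexene, and aromatised last. It comes from ring-closing metathesis at C4=C5 of an acyclic β-keto ester that carries an allyl group on C1 and a vinyl group on C3.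
- C1–C2 bond ⇒ crossed Claisen condensation of docosyl pent-4-enoate with O-silylated methyl vinylglycolate. The docosyl ester is in place from the start.

Key step: step 4

Assumption: the target SMILES contains no stereocentre and no stereogenic double bond. The compound is achiral, so the demand for a single enantiomer is met by constitution alone, and racemic methyl 2-hydroxybut-3-enoate is used. Ring atoms are numbered as in the final benzoate (C1 bears the ester).

**Step 1**
Reactants: 1 methyl 2-hydroxybut-3-enoate (racemic)
Product: 2 methyl 2-(tert-butyldimethylsilyloxy)but-3-enoate (racemic)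
Conditions: TBSCl (1.2 equiv), imidazole (2.5 equiv), CH2Cl2, 0 °C to rt
Reagents that add atoms: tert-butyldimethylsilyl chloride, CC(C)(C)[Si](C)(C)Cl
Why: Imidazole-promoted O-silylation of a secondary alcohol; the base is too weak to pull the double bond into conjugation, and the silyl ether is needed because a free hydroxyl would quench the enolate of step 3 and, in the acyclic keto ester, would lactonise onto the docosyl ester.

**Step 2**
Reactants: 3 pent-4-enoic acid; 4 1-docosanol
Product: 5 docosyl pent-4-enoate
Conditions: 3 (1.2 equiv), p-TsOH·H2O (5 mol %), toluene, reflux, Dean–Stark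
Reagents that add atoms: none
Why: Fischer esterification driven by azeotropic removal of water; hot toluene dissolves the fatty alcohol and the terminal alkene is inert to catalytic sulfonic acid.

**Step 3**
Reactants: 5 docosyl pent-4-enoate; 2 methyl 2-(tert-butyldimethylsilyloxy)but-3-enoate
Product: 8 docosyl 2-allyl-4-(tert-butyldimethylsilyloxy)-3-oxohex-5-enoate (diastereomer mixture), via lithium ester enolate 6 (not isolated), via lithium keto ester enolate 7 (not isolated)
Conditions: LDA (commercial solution, 2.2 equiv), 5 (2.2 equiv), THF (0.05 M), −78 °C; then 2 (1.0 equiv), −78 to −40 °C; AcOH, −78 °C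
Reagents that add atoms: none
Why: Crossed Claisen condensation in which the preformed enolate adds to the inductively activated α-silyloxy methyl ester, methoxide leaves, and the second equivalent of enolate stores the product as its chelated enolate, which drives the reaction and shields the future C3–H; the two sp3 centres form without control, which does not matter because both are erased on aromatisation.

**Step 4**
Reactants: 8 docosyl 2-allyl-4-(tert-butyldimethylsilyloxy)-3-oxohex-5-enoate
Product: 9 docosyl 5-(tert-butyldimethylsilyloxy)-6-oxocyclohex-3-ene-1-carboxylate (diastereomer and keto/enol mixture)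
Conditions: Grubbs II (5 mol %), degassed CH2Cl2 (5 mM), 40 °C, Ar sparge
Reagents that add atoms: none
Why: Ring-closing olefin metathesis by the metallacyclobutane (Chauvin) mechanism: the ruthenium benzylidene first exchanges with the unhindered allyl terminus, the new alkylidene adds [2+2] to the vinyl group next to the silyloxy carbon, and cycloreversion forms C4=C5 while the two terminal CH2 groups leave as ethene. The closest known reaction type is the ring-closing metathesis of acyclic dienyl ketones and allylated β-keto esters to cyclohexenones that are later aromatised to phenols. The single ring closes as an unstrained six-membered carbocycle whose endocyclic alkene can only be cis, so no alkene geometry has to be controlled. No stereocentre is created, the two existing ones (C1 and C3) are untouched and later erased, and both diastereomers of 8 can cyclise. The step needs ring closure to win over cross-metathesis oligomerisation and over double-bond migration; high dilution, the kinetic ease of six-ring formation and the low dimerisation tendency of the hindered allylic silyl ether terminus should secure the first, and degassed solvent with a short reaction time the second. The medium is neutral and aprotic, so the C3 silyloxy group should not leave together with a C6 hydrogen.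

**Step 5**
Reactants: 9 docosyl 5-(tert-butyldimethylsilyloxy)-6-oxocyclohex-3-ene-1-carboxylate
Product: 10 docosyl 5-hydroxy-6-oxocyclohex-3-ene-1-carboxylate (diastereomer and keto/enol mixture, used crude)
Conditions: HF·pyridine, pyridine-buffered THF, polypropylene vessel, 0 °C to rt; pH 7 phosphate buffer work-up
Reagents that add atoms: none
Why: Fluoride-driven cleavage of a secondary TBS ether in a weakly acidic buffered medium that is neither basic enough to remove a C6 or C3 proton nor acidic enough to ionise the C3–O bond next to the carbonyl, and the bridged lactone that attack of the new hydroxyl on the ester would give is too strained to form.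

**Step 6**
Reactants: 10 docosyl 5-hydroxy-6-oxocyclohex-3-ene-1-carboxylate
Product: 12 Gentiside J (docosyl 2,3-dihydroxybenzoate), via enedione 11 (not isolated)
Conditions: Dess–Martin periodinane (1.0 equiv), CH2Cl2, 0 °C to rt
Reagents that add atoms: none
Why: Dess–Martin oxidation of an α-hydroxy ketone to the 1,2-dione without base, after which enolisation at C1 and vinylogous enolisation at C6, catalysed by the acetic acid released, give the aromatic catechol; only one equivalent of oxidant is used because an excess would carry the catechol on to the o-quinone.

**Compound list**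

1 | methyl 2-hydroxybut-3-enoate (racemic) | C=CC(O)C(=O)OC | starting material
2 | methyl 2-(tert-butyldimethylsilyloxy)but-3-enoate (racemic) | C=CC(O[Si](C)(C)C(C)(C)C)C(=O)OC | intermediate
3 | pent-4-enoic acid | C=CCCC(=O)O | starting material
4 | 1-docosanol | CCCCCCCCCCCCCCCCCCCCCCO | starting material
5 | docosyl pent-4-enoate | CCCCCCCCCCCCCCCCCCCCCCOC(=O)CCC=C | intermediate
6 | lithium enolate of docosyl pent-4-enoate (geometry of no consequence) | [Li+].CCCCCCCCCCCCCCCCCCCCCCOC([O-])=CCC=C | intermediate
7 | lithium enolate of keto ester 8 (geometry of no consequence) | [Li+].CCCCCCCCCCCCCCCCCCCCCCOC(=O)C(CC=C)=C([O-])C(O[Si](C)(C)C(C)(C)C)C=C | intermediate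
8 | docosyl 2-allyl-4-(tert-butyldimethylsilyloxy)-3-oxohex-5-enoate (diastereomer mixture) | CCCCCCCCCCCCCCCCCCCCCCOC(=O)C(CC=C)C(=O)C(O[Si](C)(C)C(C)(C)C)C=C | intermediate
9 | docosyl 5-(tert-butyldimethylsilyloxy)-6-oxocyclohex-3-ene-1-carboxylate (diastereomer mixture) | CCCCCCCCCCCCCCCCCCCCCCOC(=O)C1CC=CC(O[Si](C)(C)C(C)(C)C)C1=O | intermediate
10 | docosyl 5-hydroxy-6-oxocyclohex-3-ene-1-carboxylate (diastereomer mixture) | CCCCCCCCCCCCCCCCCCCCCCOC(=O)C1CC=CC(O)C1=O | intermediate
11 | docosyl 5,6-dioxocyclohex-3-ene-1-carboxylate | CCCCCCCCCCCCCCCCCCCCCCOC(=O)C1CC=CC(=O)C1=O | intermediate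
12 | Gentiside J, docosyl 2,3-dihydroxybenzoate (achiral) | CCCCCCCCCCCCCCCCCCCCCCOC(=O)c1cccc(O)c1O | target

**Step count**

Total step count: 6.
Longest linear sequence: 5 steps (1 → 2 → 8 → 9 → 10 → 12, and equally 4 → 5 → 8 → 9 → 10 → 12).

**Steps most likely to fail**

**Step 4 (ring-closing metathesis).**
- The alkylidene may be held back by chelation to the 1,3-dicarbonyl unit or its enol.
- Ruthenium hydride from catalyst decay may shift the allyl double bond before closure.
- The enolised product may lose silanol on prolonged warming.

The fallback sets out from 8 and takes the ketone out of play before the metathesis. Luche reduction (NaBH4, CeCl3·7H2O, THF–MeOH, −40 °C) should give docosyl 2-allyl-4-(tert-butyldimethylsilyloxy)-3-hydroxyhex-5-enoate F1. Ring-closing metathesis of this non-enolisable, non-chelating diene (Grubbs II, CH2Cl2, 40 °C) should give docosyl 5-(tert-butyldimethylsilyloxy)-6-hydroxycyclohex-3-ene-1-carboxylate F2, which has no route to an arene while the catalyst is present. Dess–Martin oxidation of the C2 carbinol brings the material back to the route at 9.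

**Step 5 (desilylation).**
- The enol tautomer is a 1,4-cyclohexadiene with a leaving group at a doubly allylic carbon, so the C3 oxygen may be lost by 1,4-elimination with aromatisation.
- Enolisation toward C3 may move the C4=C5 double bond into conjugation, and the periodinane could not aromatise the resulting isomer.

The fallback sets out from 9 and aromatises by dehydrogenation while the oxygen is still capped. With DDQ (1.1 equiv, toluene, rt), hydride abstraction from one of the two doubly allylic positions (C6 or C3) of the enol gives an oxygen-stabilised cyclohexadienyl cation. This cation loses the remaining sp3 proton and should deliver docosyl 3-(tert-butyldimethylsilyloxy)-2-hydroxybenzoate F3. The aryl silyl ether is then cleaved with TBAF/AcOH (THF, 0 °C), which is safe once the ring is aromatic, and the route is rejoined at 12. This path also bypasses step 6, so a free catechol never meets an oxidant.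

**Step 3 (crossed Claisen condensation).**
- The hindered enolate may act as a base toward the doubly activated C2–H of 2, causing proton transfer and migration of the double bond into conjugation.
- The wax ester or its enolate may crystallise from THF at −78 °C.
- On warming, O-to-O silyl migration in the product enolate may open the way to lactonisation.

The fallback sets out from 2 and 4, uses no strong base, and runs at room temperature.
- Saponification of 2 (LiOH, THF–H2O, 0 °C, citric acid work-up) gives 2-(tert-butyldimethylsilyloxy)but-3-enoic acid F4.
- Heating 4 with Meldrum's acid in toluene gives docosyl hydrogen malonate F5.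
- F4 is activated with carbonyldiimidazole (THF, rt) to 1-[2-(tert-butyldimethylsilyloxy)but-3-enoyl]imidazole F6.
- F6 acylates the magnesium salt of F5 (i-PrMgCl, THF, rt) in a decarboxylative Claisen reaction to give docosyl 4-(tert-butyldimethylsilyloxy)-3-oxohex-5-enoate F7.
- Tsuji–Trost mono-allylation without added base (allyl methyl carbonate 1.0 equiv, Pd(PPh3)4 cat., THF, rt) rejoins the route at 8.

**Further compounds**

F1 | step 4 | docosyl 2-allyl-4-(tert-butyldimethylsilyloxy)-3-hydroxyhex-5-enoate (diastereomer mixture) | CCCCCCCCCCCCCCCCCCCCCCOC(=O)C(CC=C)C(O)C(O[Si](C)(C)C(C)(C)C)C=C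
F2 | step 4 | docosyl 5-(tert-butyldimethylsilyloxy)-6-hydroxycyclohex-3-ene-1-carboxylate (diastereomer mixture) | CCCCCCCCCCCCCCCCCCCCCCOC(=O)C1CC=CC(O[Si](C)(C)C(C)(C)C)C1O
F3 | step 5 | docosyl 3-(tert-butyldimethylsilyloxy)-2-hydroxybenzoate | CCCCCCCCCCCCCCCCCCCCCCOC(=O)c1cccc(O[Si](C)(C)C(C)(C)C)c1O
F4 | step 3 | 2-(tert-butyldimethylsilyloxy)but-3-enoic acid (racemic) | C=CC(O[Si](C)(C)C(C)(C)C)C(=O)O
F5 | step 3 | docosyl hydrogen malonate | CCCCCCCCCCCCCCCCCCCCCCOC(=O)CC(=O)O
F6 | step 3 | 1-[2-(tert-butyldimethylsilyloxy)but-3-enoyl]imidazole (racemic) | C=CC(O[Si](C)(C)C(C)(C)C)C(=O)n1ccnc1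
F7 | step 3 | docosyl 4-(tert-butyldimethylsilyloxy)-3-oxohex-5-enoate (racemic) | CCCCCCCCCCCCCCCCCCCCCCOC(=O)CC(=O)C(O[Si](C)(C)C(C)(C)C)C=C
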